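**Retrosynthetic overview**
1. Positions are named along the acyclic C20 chain: C1 (neryl OCH2), C2=C3, C6=C7, C8 (carbinol), C9 (CH2), C10 (vinylic CH), C11 (lactone α-carbon), C12 (CHOAc), C13 (lactone CH–O), C14=C15, C19 (lactone C=O); the γ-lactone ring is O–C19–C11–C12–C13.
2. Endgame: the target comes from desilylation and C12 acetylation of a hydroxy lactone; its γ-lactone ring and exocyclic (E)-C10=C11 bond come from a 3-yne-1,2-diol by syn hydro-alkoxycarbonylation of a C10≡C11 alkyne (CO becomes C19, C13–OH closes the ring).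
3. Key disconnection C9–C10: the feature used is the allylic carbinol C8, which lies between the C9 methylene and the alkenyl carbon C7, next to C10, which as the exocyclic alkene carbon of the lactone ring can be carried as an alkyne carbon. This C(sp)–CH2–CH(O)–alkenyl unit is what a vinylboronate 1,2-metallate shift leaves, so a bromoalkyne and a vinyl(alkenyl)borate are joined with formation of C9–C10, C7–C8 and the C8 stereocentre in one operation.
4. Fragments: the bromoalkyne (C10–C16, with C12/C13 from D-erythronolactone) by alkyne homologation and Wittig reaction; the alkenyl boronate (C1–C7 and the aryl allyl ether) from nerol and methyl p-coumarate by etherification, cleavage of C6=C7 and boron-Wittig olefination.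
5. Rings: the benzene ring is bought; the dioxolane is a temporary ring carried from the starting lactone and opened in step 14; the γ-lactone, the only ring built, is closed last (step 15).

Key step: step 12

Remark (assumption on the chemistry): the (Sp,Sp) enantiomer of MandyPhos is taken to deliver the (8R) boronate, by analogy with the facial sense it shows with aryl and alkenyl electrophiles; should the sense be the opposite, the (Rp,Rp) ligand is used instead.
Remark (assumption on supply): the erythronolactone acetonide, methyl p-coumarate, nerol and all named reagents are taken as commercially available.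

**Route**

Step 1
Reactants: 1 (−)-2,3-O-isopropylidene-D-erythronolactone
Product: 2 2,3-O-isopropylidene-D-erythrofuranose (lactol, anomeric mixture)
Conditions: i-Bu2AlH, CH2Cl2, −78 °C
Reagents that add atoms: none
Why: Partial hydride reduction of a γ-lactone by i-Bu2AlH at low temperature should stop at the lactol because the tetrahedral aluminium hemiacetal survives until work-up, and the two stereocentres (later C12 and C13) are not touched.

Step 2
Reactants: 2 2,3-O-isopropylidene-D-erythrofuranose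
Product: 3 [(4R,5S)-5-ethynyl-2,2-dimethyl-1,3-dioxolan-4-yl]methanol
Conditions: dimethyl (1-diazo-2-oxopropyl)phosphonate, K2CO3, MeOH, 0 °C to rt
Reagents that add atoms: dimethyl (1-diazo-2-oxopropyl)phosphonate, COP(=O)(OC)C(=[N+]=[N-])C(C)=O
Why: Seyferth–Gilbert homologation in the Ohira–Bestmann version on the open hydroxy-aldehyde form of the lactol should give the terminal alkyne (C10≡C11) by 1,2-hydrogen shift of the alkylidene carbene, the mild carbonate base being chosen to keep the α-alkoxy centre (C12) from epimerising.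

Step 3
Reactants: 3 [(4R,5S)-5-ethynyl-2,2-dimethyl-1,3-dioxolan-4-yl]methanol
Product: 4 (4S,5S)-5-ethynyl-2,2-dimethyl-1,3-dioxolane-4-carbaldehyde
Conditions: PhI(OAc)2, TEMPO (catalytic), CH2Cl2, rt
Reagents that add atoms: none
Why: Oxoammonium (TEMPO) oxidation of the primary alcohol should stop at the aldehyde under non-basic conditions, so that the cis-dioxolane α-centre (C13) is not epimerised.

Step 4
Reactants: 4 (4S,5S)-5-ethynyl-2,2-dimethyl-1,3-dioxolane-4-carbaldehyde
Product: 5 (4S,5R)-4-ethynyl-2,2-dimethyl-5-(2-methylprop-1-en-1-yl)-1,3-dioxolane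
Conditions: isopropyltriphenylphosphonium iodide, n-BuLi, THF, −78 °C to 0 °C (ylide pre-formed, aldehyde added at −78 °C)
Reagents that add atoms: isopropyltriphenylphosphonium iodide, CC(C)[P+](c1ccccc1)(c1ccccc1)c1ccccc1.[I-]
Why: Wittig olefination with the non-stabilised isopropylidene ylide should install the C14=C15 alkene (no E/Z question arises), the ylide being too weak a base to deprotonate the terminal alkyne and the low temperature limiting epimerisation at C13.

Step 5
Reactants: 5 (4S,5R)-4-ethynyl-2,2-dimethyl-5-(2-methylprop-1-en-1-yl)-1,3-dioxolane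
Product: 6 (4S,5R)-4-(bromoethynyl)-2,2-dimethyl-5-(2-methylprop-1-en-1-yl)-1,3-dioxolane
Conditions: N-bromosuccinimide, AgNO3 (catalytic), acetone, rt
Reagents that add atoms: N-bromosuccinimide, O=C1CCC(=O)N1Br
Why: Silver-acetylide-mediated electrophilic bromination of the alkyne C–H should be much faster than attack of N-bromosuccinimide on the trisubstituted alkene and gives the 1-bromoalkyne that serves as the C10 electrophile.

Step 6
Reactants: 7 methyl (2E)-3-(4-hydroxyphenyl)prop-2-enoate (methyl p-coumarate)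
Product: 8 methyl (2E)-3-{4-[(triisopropylsilyl)oxy]phenyl}prop-2-enoate
Conditions: i-Pr3SiCl, imidazole, DMF, rt
Reagents that add atoms: chlorotriisopropylsilane, CC(C)[Si](Cl)(C(C)C)C(C)C
Why: O-Silylation of the phenol should give a triisopropylsilyl ether robust enough for the alkoxide, organometallic, oxidative and acidic steps that follow and removable by fluoride at the end.

Step 7
Reactants: 8 methyl (2E)-3-{4-[(triisopropylsilyl)oxy]phenyl}prop-2-enoate
Product: 9 (2E)-3-{4-[(triisopropylsilyl)oxy]phenyl}prop-2-en-1-ol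
Conditions: i-Bu2AlH (2.2 equiv), CH2Cl2, −78 °C
Reagents that add atoms: none
Why: 1,2-Reduction of the cinnamate ester by i-Bu2AlH should give the allylic alcohol without touching the (E)-alkene.

Step 8
Reactants: 9 (2E)-3-{4-[(triisopropylsilyl)oxy]phenyl}prop-2-en-1-ol
Product: 10 {4-[(1E)-3-bromoprop-1-en-1-yl]phenoxy}triisopropylsilane
Conditions: CBr4, PPh3, CH2Cl2, 0 °C
Reagents that add atoms: carbon tetrabromide, BrC(Br)(Br)Br
Why: The Appel reaction should convert the primary allylic alcohol into the cinnamyl bromide under neutral conditions with the (E)-geometry retained.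

Step 9
Reactants: 10 {4-[(1E)-3-bromoprop-1-en-1-yl]phenoxy}triisopropylsilane; 11 nerol, (2Z)-3,7-dimethylocta-2,6-dien-1-ol
Product: 12 [4-((1E)-3-{[(2Z)-3,7-dimethylocta-2,6-dien-1-yl]oxy}prop-1-en-1-yl)phenoxy]triisopropylsilane
Conditions: NaH, THF, 0 °C (alkoxide of 11 pre-formed); then 10, 0 °C to rt
Reagents that add atoms: none
Why: Williamson ether synthesis, in which the neryl alkoxide displaces the primary cinnamyl bromide by SN2, should leave the (2Z)-geometry of nerol and the (E)-cinnamyl geometry unchanged.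

Step 10
Reactants: 12 [4-((1E)-3-{[(2Z)-3,7-dimethylocta-2,6-dien-1-yl]oxy}prop-1-en-1-yl)phenoxy]triisopropylsilane
Product: 14 (4Z)-4-methyl-6-{[(2E)-3-{4-[(triisopropylsilyl)oxy]phenyl}prop-2-en-1-yl]oxy}hex-4-enal, via epoxide 13 (not isolated)
Conditions: mCPBA (1.0 equiv), CH2Cl2, −20 °C; then H5IO6, THF/H2O, 0 °C
Reagents that add atoms: 3-chloroperoxybenzoic acid (mCPBA), OOC(=O)c1cccc(Cl)c1
Why: Prilezhaev epoxidation should pick the most electron-rich, distal trisubstituted C6=C7 alkene (the other two alkenes carry a deactivating allylic ether oxygen), and periodic acid then opens and cleaves the epoxide to the C6 aldehyde with loss of acetone.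

Step 11
Reactants: 14 (4Z)-4-methyl-6-{[(2E)-3-{4-[(triisopropylsilyl)oxy]phenyl}prop-2-en-1-yl]oxy}hex-4-enal
Product: 15 2-[(2Z,6Z)-6-methyl-8-{[(2E)-3-{4-[(triisopropylsilyl)oxy]phenyl}prop-2-en-1-yl]oxy}octa-2,6-dien-2-yl]-4,4,5,5-tetramethyl-1,3,2-dioxaborolane
Conditions: 1,1-bis(pinacolboryl)ethane, lithium 2,2,6,6-tetramethylpiperidide (LiTMP), THF, 0 °C; then 14, −78 °C to rt
Reagents that add atoms: 2,2'-(ethane-1,1-diyl)bis(4,4,5,5-tetramethyl-1,3,2-dioxaborolane), CC(B1OC(C)(C)C(C)(C)O1)B1OC(C)(C)C(C)(C)O1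
Why: Boron-Wittig olefination, in which the α-boryl carbanion adds to the aldehyde and syn B–O elimination follows, should give the trisubstituted alkenyl boronate with the chain trans to boron (the aldehyde substituent avoids the remaining, larger boryl group in the four-membered oxaboretane), which fixes the later (6E)-geometry.

Step 12
Reactants: 15 the alkenyl pinacol boronate; 6 (4S,5R)-4-(bromoethynyl)-2,2-dimethyl-5-(2-methylprop-1-en-1-yl)-1,3-dioxolane
Product: 18 (4R,5E,9Z)-1-[(4S,5R)-2,2-dimethyl-5-(2-methylprop-1-en-1-yl)-1,3-dioxolan-4-yl]-5,9-dimethyl-11-{[(2E)-3-{4-[(triisopropylsilyl)oxy]phenyl}prop-2-en-1-yl]oxy}undeca-5,9-dien-1-yn-4-ol, via vinyl alkenyl borate 16 (not isolated), via allyl boronate 17 (not isolated)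
Conditions: vinylmagnesium bromide (1.0 equiv), THF, 0 °C to rt; then 6 (1.1 equiv), Pd(OAc)2 (5 mol %), (Sp,Sp)-MandyPhos (6 mol %), NaOTf, THF/DMSO, 40 °C; then H2O2, pH 7 phosphate buffer, 0 °C to rt
Reagents that add atoms: vinylmagnesium bromide, C=C[Mg]Br; hydrogen peroxide, OO
Why: Proposed new method: zerovalent palladium should insert into the C(sp)–Br bond of 6 and, after bromide-for-triflate exchange, the cationic alkynylpalladium should bind the unsubstituted vinyl group of borate 16 and induce an anti 1,2-shift of the C7 alkenyl group from boron to C8 while C9 bonds to palladium, after which C(sp3)–C(sp) reductive elimination makes the C9–C10 bond and buffered peroxide turns C8–B of 17 into C8–OH with retention. The closest known reaction type is the palladium/MandyPhos conjunctive cross-coupling of vinyl(alkenyl)borates with aryl and alkenyl triflates or halides to α-chiral allyl boronates; a 1-bromoalkyne has not been shown as the electrophile, but it undergoes the same oxidative addition and is an established partner of organoboron reagents in palladium catalysis. No ring is closed in this step. The new stereocentre C8 is set by the chiral bisphosphine on palladium during the metallate shift (catalyst control, the dioxolane stereocentres of 6 being remote) and is carried unchanged through the stereoretentive oxidation. The step needs the vinyl group and not the trisubstituted alkenyl group to be the π-acceptor, which the much lower steric demand of the vinyl group should secure, and it needs the metallate shift to outrun direct boron-to-palladium transfer of an alkenyl group, which the wide-bite-angle ligand, the triflate additive and the exact stoichiometry of vinylmagnesium bromide (none left over to attack 6) are chosen to secure.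

Step 13
Reactants: 18 the (8R) homopropargylic alcohol
Product: 19 triisopropylsilyl ether of 18 at C8–OH
Conditions: i-Pr3SiOTf, 2,6-lutidine, CH2Cl2, −78 °C to 0 °C
Reagents that add atoms: triisopropylsilyl trifluoromethanesulfonate, CC(C)[Si](OS(=O)(=O)C(F)(F)F)(C(C)C)C(C)C
Why: O-Silylation of the only free hydroxyl masks C8–OH, so that C12–OH and C13–OH can be told apart from it once the dioxolane is opened.

Step 14
Reactants: 19 the C8 silyl ether
Product: 20 (4R,5S,9R,10E,14Z)-2,10,14-trimethyl-9-[(triisopropylsilyl)oxy]-16-{[(2E)-3-{4-[(triisopropylsilyl)oxy]phenyl}prop-2-en-1-yl]oxy}hexadeca-2,10,14-trien-6-yne-4,5-diol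
Conditions: AcOH/H2O (4:1), 40 °C
Reagents that add atoms: none
Why: Mild acid hydrolysis of the isopropylidene acetal (protonation at an acetal oxygen, loss of acetone) should free the C12/C13 diol while the secondary and the aryl triisopropylsilyl ethers, both far more acid-stable, survive.

Step 15
Reactants: 20 the 3-yne-1,2-diol
Product: 21 (3E,4S,5R)-3-[(3R,4E,8Z)-4,8-dimethyl-3-[(triisopropylsilyl)oxy]-10-{[(2E)-3-{4-[(triisopropylsilyl)oxy]phenyl}prop-2-en-1-yl]oxy}deca-4,8-dien-1-ylidene]-4-hydroxy-5-(2-methylprop-1-en-1-yl)oxolan-2-one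
Conditions: PdCl2 (5 mol %), PPh3 (10 mol %), SnCl2 (5 mol %), CO (7 atm), MeCN, 75 °C
Reagents that add atoms: carbon monoxide, [C-]#[O+]
Why: Palladium-catalysed cyclocarbonylation of a homopropargylic alcohol: the alkoxycarbonylpalladium species formed at C13–OH should add syn across C10≡C11 in a 5-exo-dig mode (C19 to C11) and protonolysis of the C10–Pd bond leaves hydrogen cis to the carbonyl, so that the γ-lactone ring and the (E)-exocyclic alkene (C9 cis to C12) form together, the propargylic C12–OH being unable to close a four-membered ring.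

Step 16
Reactants: 21 the hydroxy lactone
Product: 22 (3E,4S,5R)-4-acetoxy analogue of 21 (acetate at C12)
Conditions: Ac2O, pyridine, DMAP (catalytic), CH2Cl2, 0 °C
Reagents that add atoms: acetic anhydride, CC(=O)OC(C)=O
Why: Acylation of the only free hydroxyl (C12–OH) under mild base should be clean because C11 carries no hydrogen, so that β-elimination of the new allylic acetate is not possible.

Step 17
Reactants: 22 the bis-silylated acetate
Product: 23 target, (2R,3S,4E)-4-[(3R,4E,8Z)-3-hydroxy-10-{[(2E)-3-(4-hydroxyphenyl)prop-2-en-1-yl]oxy}-4,8-dimethyldeca-4,8-dien-1-ylidene]-2-(2-methylprop-1-en-1-yl)-5-oxooxolan-3-yl acetate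
Conditions: Bu4NF, AcOH (1:1), THF, 0 °C to rt
Reagents that add atoms: none
Why: Fluoride-induced desilylation should remove both triisopropylsilyl ethers, the acetic acid buffer protonating the phenoxide at once so that it cannot add to the alkylidene lactone or displace the allylic acetate.

**Compound list**
1 | (3aR,6aR)-2,2-dimethyldihydrofuro[3,4-d][1,3]dioxol-4(3aH)-one, (−)-2,3-O-isopropylidene-D-erythronolactone | CC1(C)O[C@@H]2COC(=O)[C@@H]2O1 | starting material
2 | 2,3-O-isopropylidene-D-erythrofuranose (lactol, anomeric mixture) | CC1(C)O[C@@H]2COC(O)[C@@H]2O1 | intermediate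
3 | [(4R,5S)-5-ethynyl-2,2-dimethyl-1,3-dioxolan-4-yl]methanol | C#C[C@@H]1OC(C)(C)O[C@@H]1CO | intermediate
4 | (4S,5S)-5-ethynyl-2,2-dimethyl-1,3-dioxolane-4-carbaldehyde | C#C[C@@H]1OC(C)(C)O[C@@H]1C=O | intermediate
5 | (4S,5R)-4-ethynyl-2,2-dimethyl-5-(2-methylprop-1-en-1-yl)-1,3-dioxolane | C#C[C@@H]1OC(C)(C)O[C@@H]1C=C(C)C | intermediate
6 | (4S,5R)-4-(bromoethynyl)-2,2-dimethyl-5-(2-methylprop-1-en-1-yl)-1,3-dioxolane | BrC#C[C@@H]1OC(C)(C)O[C@@H]1C=C(C)C | intermediate
7 | methyl (2E)-3-(4-hydroxyphenyl)prop-2-enoate | COC(=O)/C=C/c1ccc(O)cc1 | starting material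
8 | methyl (2E)-3-{4-[(triisopropylsilyl)oxy]phenyl}prop-2-enoate | COC(=O)/C=C/c1ccc(O[Si](C(C)C)(C(C)C)C(C)C)cc1 | intermediate
9 | (2E)-3-{4-[(triisopropylsilyl)oxy]phenyl}prop-2-en-1-ol | OC/C=C/c1ccc(O[Si](C(C)C)(C(C)C)C(C)C)cc1 | intermediate
10 | {4-[(1E)-3-bromoprop-1-en-1-yl]phenoxy}triisopropylsilane | BrC/C=C/c1ccc(O[Si](C(C)C)(C(C)C)C(C)C)cc1 | intermediate
11 | nerol, (2Z)-3,7-dimethylocta-2,6-dien-1-ol | CC(C)=CCC/C(C)=C\CO | starting material
12 | [4-((1E)-3-{[(2Z)-3,7-dimethylocta-2,6-dien-1-yl]oxy}prop-1-en-1-yl)phenoxy]triisopropylsilane | CC(C)=CCC/C(C)=C\COC/C=C/c1ccc(O[Si](C(C)C)(C(C)C)C(C)C)cc1 | intermediate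
13 | racemic 6,7-epoxide of 12 (3,3-dimethyloxirane at the chain end) | CC1(C)OC1CC/C(C)=C\COC/C=C/c2ccc(O[Si](C(C)C)(C(C)C)C(C)C)cc2 | intermediate
14 | (4Z)-4-methyl-6-{[(2E)-3-{4-[(triisopropylsilyl)oxy]phenyl}prop-2-en-1-yl]oxy}hex-4-enal | O=CCC/C(C)=C\COC/C=C/c1ccc(O[Si](C(C)C)(C(C)C)C(C)C)cc1 | intermediate
15 | 2-[(2Z,6Z)-6-methyl-8-{[(2E)-3-{4-[(triisopropylsilyl)oxy]phenyl}prop-2-en-1-yl]oxy}octa-2,6-dien-2-yl]-4,4,5,5-tetramethyl-1,3,2-dioxaborolane | C/C(B1OC(C)(C)C(C)(C)O1)=C\CC/C(C)=C\COC/C=C/c1ccc(O[Si](C(C)C)(C(C)C)C(C)C)cc1 | intermediate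
16 | bromomagnesium vinyl(pinacolato)borate of 15 (boron carries the vinyl group and the (2Z,6Z)-alkenyl group) | C=C[B-]1(OC(C)(C)C(C)(C)O1)/C(C)=C/CC/C(C)=C\COC/C=C/c2ccc(O[Si](C(C)C)(C(C)C)C(C)C)cc2.[Mg+]Br | intermediate
17 | (4S,5R)-4-[(4R,5E,9Z)-5,9-dimethyl-4-(4,4,5,5-tetramethyl-1,3,2-dioxaborolan-2-yl)-11-{[(2E)-3-{4-[(triisopropylsilyl)oxy]phenyl}prop-2-en-1-yl]oxy}undeca-5,9-dien-1-yn-1-yl]-2,2-dimethyl-5-(2-methylprop-1-en-1-yl)-1,3-dioxolane | CC1(C)O[C@H](C=C(C)C)[C@H](C#CC[C@@H](B2OC(C)(C)C(C)(C)O2)/C(C)=C/CC/C(C)=C\COC/C=C/c2ccc(O[Si](C(C)C)(C(C)C)C(C)C)cc2)O1 | intermediate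
18 | (4R,5E,9Z)-1-[(4S,5R)-2,2-dimethyl-5-(2-methylprop-1-en-1-yl)-1,3-dioxolan-4-yl]-5,9-dimethyl-11-{[(2E)-3-{4-[(triisopropylsilyl)oxy]phenyl}prop-2-en-1-yl]oxy}undeca-5,9-dien-1-yn-4-ol | CC1(C)O[C@H](C=C(C)C)[C@H](C#CC[C@@H](O)/C(C)=C/CC/C(C)=C\COC/C=C/c2ccc(O[Si](C(C)C)(C(C)C)C(C)C)cc2)O1 | intermediate
19 | C8 triisopropylsilyl ether of 18 | CC1(C)O[C@H](C=C(C)C)[C@H](C#CC[C@@H](O[Si](C(C)C)(C(C)C)C(C)C)/C(C)=C/CC/C(C)=C\COC/C=C/c2ccc(O[Si](C(C)C)(C(C)C)C(C)C)cc2)O1 | intermediate
20 | (4R,5S,9R,10E,14Z)-2,10,14-trimethyl-9-[(triisopropylsilyl)oxy]-16-{[(2E)-3-{4-[(triisopropylsilyl)oxy]phenyl}prop-2-en-1-yl]oxy}hexadeca-2,10,14-trien-6-yne-4,5-diol | CC(C)=C[C@@H](O)[C@@H](O)C#CC[C@@H](O[Si](C(C)C)(C(C)C)C(C)C)/C(C)=C/CC/C(C)=C\COC/C=C/c1ccc(O[Si](C(C)C)(C(C)C)C(C)C)cc1 | intermediate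
21 | (3E,4S,5R)-3-[(3R,4E,8Z)-4,8-dimethyl-3-[(triisopropylsilyl)oxy]-10-{[(2E)-3-{4-[(triisopropylsilyl)oxy]phenyl}prop-2-en-1-yl]oxy}deca-4,8-dien-1-ylidene]-4-hydroxy-5-(2-methylprop-1-en-1-yl)oxolan-2-one | O[C@H]1/C(=C\C[C@@H](O[Si](C(C)C)(C(C)C)C(C)C)/C(C)=C/CC/C(C)=C\COC/C=C/c2ccc(O[Si](C(C)C)(C(C)C)C(C)C)cc2)C(=O)O[C@@H]1C=C(C)C | intermediate
22 | C12 acetate of 21, (2R,3S,4E)-4-[(3R,4E,8Z)-4,8-dimethyl-3-[(triisopropylsilyl)oxy]-10-{[(2E)-3-{4-[(triisopropylsilyl)oxy]phenyl}prop-2-en-1-yl]oxy}deca-4,8-dien-1-ylidene]-2-(2-methylprop-1-en-1-yl)-5-oxooxolan-3-yl acetate | CC(=O)O[C@H]1/C(=C\C[C@@H](O[Si](C(C)C)(C(C)C)C(C)C)/C(C)=C/CC/C(C)=C\COC/C=C/c2ccc(O[Si](C(C)C)(C(C)C)C(C)C)cc2)C(=O)O[C@@H]1C=C(C)C | intermediate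
23 | (2R,3S,4E)-4-[(3R,4E,8Z)-3-hydroxy-10-{[(2E)-3-(4-hydroxyphenyl)prop-2-en-1-yl]oxy}-4,8-dimethyldeca-4,8-dien-1-ylidene]-2-(2-methylprop-1-en-1-yl)-5-oxooxolan-3-yl acetate | CC(=O)O[C@H]1/C(=C\C[C@@H](O)/C(C)=C/CC/C(C)=C\COC/C=C/c2ccc(O)cc2)C(=O)O[C@@H]1C=C(C)C | target

**Totals**
Total step count: 17.
Longest linear sequence: 12 steps (steps 6 to 17, from methyl p-coumarate 7); the branch from lactone 1 runs 11 steps (steps 1 to 5, then 12 to 17).

**Three steps most likely to fail**

Step 12 (bears the label). What may go wrong: direct boron-to-palladium transfer of the vinyl or alkenyl group (Suzuki-type enyne formation) or reductive homocoupling of the bromoalkyne may outrun the metallate shift, and facial control at C8 may be weak. The fallback uses known chemistry only, sets out from 12 and 5 and comes back to the route at 18. Allylic oxidation of ether 12 at the (E)-methyl group of its terminal alkene (SeO2 catalytic, t-BuOOH, then MnO2) would give the (2E)-enal F1. Corey–Chaykovsky methylenation (trimethylsulfonium iodide, n-BuLi, THF) would give the racemic alkenyl oxirane F2. Hydrolytic kinetic resolution with a chiral (salen)Co(OAc) catalyst and 0.55 equivalents of water would leave the (S)-oxirane F3 beside the (R)-diol F4. The lithium acetylide of 5 (n-BuLi, THF/DMPU, no Lewis acid) would then open F3 by SN2 attack at its unsubstituted carbon (C9) and give 18 directly, with C8 fixed by the epoxide.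

Step 15. What may go wrong: π-acid-induced 5-endo cycloisomerisation of the 3-yne-1,2-diol with loss of water (furan formation), or ionisation of the allylic C13–OH, may outrun carbonylation. The fallback sets out from 20 and comes back at 21. Titanocene-catalysed hydromagnesiation (i-BuMgBr in excess, Cp2TiCl2 catalytic, Et2O, rt), directed by the propargylic C12 alkoxide, would add H and Mg syn across the alkyne with magnesium on C11. Quenching with CO2 would give the (E)-configured carboxylic acid F5 (carboxyl trans to C9), which on acidic work-up lactonises onto C13–OH to give 21.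

Step 11. What may go wrong: loss of stereocontrol in the B–O elimination (wrong alkene isomer) or enolisation and self-condensation of the aldehyde by the basic carbanion. The fallback sets out from 14 and comes back at 15. Seyferth–Gilbert homologation (Ohira–Bestmann reagent, K2CO3, MeOH) would give the terminal alkyne F6, and C-methylation (n-BuLi, MeI) the 2-alkyne F7. Hydrozirconation with excess Cp2Zr(H)Cl (equilibration to the regioisomer with zirconium on the methyl-bearing carbon) and iodinolysis would give the (E)-2-iodoalkene F8. Iodine–lithium exchange (t-BuLi, −78 °C) and trapping with 2-isopropoxy-4,4,5,5-tetramethyl-1,3,2-dioxaborolane would give 15 with the geometry retained.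

**Further compounds**
F1 | step 12 | (2E,6Z)-2,6-dimethyl-8-{[(2E)-3-{4-[(triisopropylsilyl)oxy]phenyl}prop-2-en-1-yl]oxy}octa-2,6-dienal | O=C/C(C)=C/CC/C(C)=C\COC/C=C/c1ccc(O[Si](C(C)C)(C(C)C)C(C)C)cc1
F2 | step 12 | racemic 2-[(2E,6Z)-6-methyl-8-{[(2E)-3-{4-[(triisopropylsilyl)oxy]phenyl}prop-2-en-1-yl]oxy}octa-2,6-dien-2-yl]oxirane | C1OC1/C(C)=C/CC/C(C)=C\COC/C=C/c2ccc(O[Si](C(C)C)(C(C)C)C(C)C)cc2
F3 | step 12 | (2S)-2-[(2E,6Z)-6-methyl-8-{[(2E)-3-{4-[(triisopropylsilyl)oxy]phenyl}prop-2-en-1-yl]oxy}octa-2,6-dien-2-yl]oxirane | C1O[C@H]1/C(C)=C/CC/C(C)=C\COC/C=C/c2ccc(O[Si](C(C)C)(C(C)C)C(C)C)cc2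
F4 | step 12 | (2R,3E,7Z)-3,7-dimethyl-9-{[(2E)-3-{4-[(triisopropylsilyl)oxy]phenyl}prop-2-en-1-yl]oxy}nona-3,7-diene-1,2-diol | OC[C@H](O)/C(C)=C/CC/C(C)=C\COC/C=C/c2ccc(O[Si](C(C)C)(C(C)C)C(C)C)cc2
F5 | step 15 | (2E,5R,6E,10Z)-2-[(1S,2R)-1,2-dihydroxy-4-methylpent-3-en-1-yl]-6,10-dimethyl-5-[(triisopropylsilyl)oxy]-12-{[(2E)-3-{4-[(triisopropylsilyl)oxy]phenyl}prop-2-en-1-yl]oxy}dodeca-2,6,10-trienoic acid | OC(=O)/C(=C/C[C@@H](O[Si](C(C)C)(C(C)C)C(C)C)/C(C)=C/CC/C(C)=C\COC/C=C/c1ccc(O[Si](C(C)C)(C(C)C)C(C)C)cc1)[C@H](O)[C@H](O)C=C(C)C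
F6 | step 11 | {4-[(1E)-3-{[(2Z)-3-methylhept-2-en-6-yn-1-yl]oxy}prop-1-en-1-yl]phenoxy}triisopropylsilane | C#CCC/C(C)=C\COC/C=C/c1ccc(O[Si](C(C)C)(C(C)C)C(C)C)cc1
F7 | step 11 | {4-[(1E)-3-{[(2Z)-3-methyloct-2-en-6-yn-1-yl]oxy}prop-1-en-1-yl]phenoxy}triisopropylsilane | CC#CCC/C(C)=C\COC/C=C/c1ccc(O[Si](C(C)C)(C(C)C)C(C)C)cc1
F8 | step 11 | {4-[(1E)-3-{[(2Z,6E)-7-iodo-3-methylocta-2,6-dien-1-yl]oxy}prop-1-en-1-yl]phenoxy}triisopropylsilane | C/C(I)=C\CC/C(C)=C\COC/C=C/c1ccc(O[Si](C(C)C)(C(C)C)C(C)C)cc1
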